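Thursday's target could not have been growing in proportion to the substrate. It gained 8.1% up to 10.0 min and 8.7 percentage points from there to 20.0 min, equal within the scatter of 1 point, though substrate stood at 30.0% by the end, less than the 58.8% at the midpoint. That run charged 70 mM of substrate, with gas phase held at a saturation of 28 mM and no gas in solution at the start, in a closed stirred flask at constant temperature.

Thursday's run (percent of the substrate charged)

| time / min | target / % | substrate / % |
|---|---|---|
| 1.33 | 0.7 | 92.5 |
| 4.00 | 3.9 | 81.8 |
| 6.00 | 6.6 | 72.3 |
| 10.0 | 8.1 | 58.8 |
| 15.0 | 15.2 | 42.0 |
| 20.0 | 16.8 | 30.0 |

(each reading ± 1 percentage point)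

The new flask charges 47 mM of substrate, with gas phase held at the same saturation of 28 mM, for 1.0 h.

- the target standing at 1.0 h, as a percentage of the substrate charged
- concentration of dissolved gas in solution at 1.0 h, in percent of saturation

I first turned the substrate's fall into a lifetime, τ = 16.6 min, shorter than 1.0 h, so if it carried over, the flask would use nearly its whole charge. I then reckoned two extreme flasks. In the first, target keeps a fixed selectivity s, its share of substrate lost, read between 4.00 min and 20.0 min as 24.9%, which shows 24.9% at any charge. In the second, gas passage sets the pace, so a spent charge yields a fixed amount, the target stock T = s times Thursday's charge, 17.4 mM, which is 37.0% of 47 mM. Thursday's steady gain argued against the first extreme, and target's need for substrate against the second, so I expected the flask between them; having no ground for leaning towards either, I committed to the midpoint of 31.0%.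

The forecast, which differs from my reckoning, gave 24% and 97%, holding that “Target tracks substrate consumed at roughly 0.25”.

The flask gave 34.5% and 93.9%.

    gas phase ⇌ dissolved gas, rate k1*(csat - [dissolved gas]) (kL = 0.0870 /min)
    substrate + dissolved gas → target (k = 2.55 /M/min)
    substrate + target → side product (k = 1.61 /M/min)
    2 substrate → homo dimer (k = 0.306 /M/min)

That target is 16.2 mM in the flask, beside the stock of 17.4 mM. The neighbour charged with 80 mM for the same time has the stock predict 21.7%, and it gave 22.6%, or 18.1 mM. Homo dimer stood at 28.8% in the flask and 40.9% in that neighbour.

The readings come from a simulation with constants of no real substance; the scatter is artificial.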